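**Strategy.** The target is an epicatechin-(4β→6)-epigallocatechin digallate. Its upper C4 is a benzylic carbon held by two electron-rich arene carbons, C4a of upper ring A and C6' of lower ring D, so C4 is traced back to an aldehyde carbon that undergoes two successive Friedel–Crafts arylations. In one operation the key step closes ring C through the C4–C4a bond, joins the two flavan halves through the C4–C6' bond and sets the C4 stereocentre trans to O3. Its precursor is an open-chain (2S,3R)-2-benzyloxy-3-aryl-3-aryloxypropanal carrying the C2 and C3 stereocentres, used with a C8'-brominated, perbenzylated epigallocatechin digallate as the second arene.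

Key step: step 17

Remark: 3,4-bis(benzyloxy)benzaldehyde, 1,3-bis(benzyloxy)-5-bromobenzene, 3,5-bis(benzyloxy)phenol and 3,4,5-tris(benzyloxy)benzoic acid are taken as catalogue chemicals; the upper C4 is described as 3,4-trans (4β) because its CIP letter changes with the substituents on ring D.

Step 1
Reactants: 1 (S)-4-benzyl-2-oxazolidinone; 2 benzyloxyacetyl chloride
Product: 4 (S)-4-benzyl-3-[(benzyloxy)acetyl]oxazolidin-2-one, via lithium oxazolidinide 3 (not isolated)
Conditions: n-BuLi, THF, −78 °C; then 2, −78 → 0 °C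
Reagents that add atoms: none
Why: N-acylation of the lithiated auxiliary by the acid chloride is the standard way to load a glycolate onto an oxazolidinone and touches no stereocentre.

Step 2
Reactants: 4 (S)-4-benzyl-3-[(benzyloxy)acetyl]oxazolidin-2-one; 5 3,4-bis(benzyloxy)benzaldehyde
Product: 7 (S)-4-benzyl-3-[(2S,3R)-2-(benzyloxy)-3-[3,4-bis(benzyloxy)phenyl]-3-hydroxypropanoyl]oxazolidin-2-one, via boron enolate 6 (not isolated)
Conditions: Bu2BOTf, Et3N, CH2Cl2, −78 → 0 °C; 5, −78 → 0 °C; then pH 7 buffer, MeOH, aq. H2O2, 0 °C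
Reagents that add atoms: none
Why: Evans boron syn-aldol of a glycolate: the Z-enolate reacts through a Zimmerman–Traxler chair on the face away from the auxiliary benzyl group, setting C2 (S) and C3 (R) in the syn relationship that becomes the 2,3-cis pattern of the upper flavan.

Step 3
Reactants: 7 syn-aldol adduct
Product: 8 (2S,3R)-2-(benzyloxy)-3-[3,4-bis(benzyloxy)phenyl]-3-hydroxy-N-methoxy-N-methylpropanamide
Conditions: MeNH(OMe)·HCl, AlMe3, CH2Cl2, −10 °C → rt; aq. potassium sodium tartrate
Reagents that add atoms: N,O-dimethylhydroxylamine hydrochloride, CNOC.Cl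
Why: Aluminium-amide transamidation (Weinreb amide formation) of β-hydroxy imides is assisted by the free hydroxyl, removes the base-sensitive auxiliary and leaves both stereocentres untouched.

Step 4
Reactants: 8 β-hydroxy Weinreb amide; 9 1,3-bis(benzyloxy)-5-bromobenzene
Product: 10 (2S,3R)-2-(benzyloxy)-3-[3,4-bis(benzyloxy)phenyl]-3-[3,5-bis(benzyloxy)phenoxy]-N-methoxy-N-methylpropanamide
Conditions: [Pd(allyl)Cl]2 (2 mol %), RockPhos (6 mol %), Cs2CO3, toluene, 90 °C
Reagents that add atoms: none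
Why: Buchwald–Hartwig-type palladium-catalysed C–O coupling of a secondary alcohol with an aryl bromide forms the bond at the aryl carbon, so the carbinol carbon keeps its R configuration, and the bulky biarylphosphine favours reductive elimination over β-hydride elimination.

Step 5
Reactants: 10 aryl ether Weinreb amide
Product: 11 (2S,3R)-2-(benzyloxy)-3-[3,4-bis(benzyloxy)phenyl]-3-[3,5-bis(benzyloxy)phenoxy]propanal
Conditions: i-Bu2AlH, THF, −78 °C; aq. potassium sodium tartrate; used at once
Reagents that add atoms: none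
Why: Hydride reduction of a Weinreb amide stops at the aldehyde oxidation level, and the cold, non-basic work-up leaves the α-alkoxy stereocentre intact.

Step 6
Reactants: 12 methyl gallate
Product: 13 methyl 3,4-bis(benzyloxy)-5-hydroxybenzoate
Conditions: BnBr (2.0 equiv), K2CO3 (2.0 equiv), KI (cat.), acetone, reflux
Reagents that add atoms: benzyl bromide, BrCc1ccccc1
Why: Williamson etherification with limiting halide alkylates the most acidic para hydroxyl first and then one of the two equivalent meta hydroxyls, so the dibenzyl ether is a single regioisomer separable from mono- and tri-ethers.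

Step 7
Reactants: 13 methyl 3,4-bis(benzyloxy)-5-hydroxybenzoate
Product: 14 methyl 3-(allyloxy)-4,5-bis(benzyloxy)benzoate
Conditions: allyl bromide, K2CO3, DMF, 50 °C
Reagents that add atoms: allyl bromide, C=CCBr
Why: Williamson allylation of the one remaining phenol marks the meta oxygen of ring E that will later carry a gallate.

Step 8
Reactants: 14 methyl 3-(allyloxy)-4,5-bis(benzyloxy)benzoate
Product: 15 [3-(allyloxy)-4,5-bis(benzyloxy)phenyl]methanol
Conditions: LiAlH4, THF, 0 °C
Reagents that add atoms: none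
Why: LiAlH4 reduces the aryl ester to the benzylic alcohol while aryl ethers and the isolated allyl alkene are inert.

Step 9
Reactants: 15 [3-(allyloxy)-4,5-bis(benzyloxy)phenyl]methanol
Product: 16 3-(allyloxy)-4,5-bis(benzyloxy)benzaldehyde
Conditions: MnO2, CH2Cl2, rt
Reagents that add atoms: none
Why: MnO2 oxidises benzylic alcohols selectively to aldehydes without over-oxidation.

Step 10
Reactants: 16 3-(allyloxy)-4,5-bis(benzyloxy)benzaldehyde
Product: 17 rac-1-[3-(allyloxy)-4,5-bis(benzyloxy)phenyl]prop-2-en-1-ol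
Conditions: CH2=CHMgBr, THF, −78 → 0 °C; aq. NH4Cl
Reagents that add atoms: vinylmagnesium bromide, C=C[Mg]Br
Why: Grignard addition of a vinyl nucleophile to the aldehyde gives the racemic secondary allylic alcohol needed for resolution.

Step 11
Reactants: 17 racemic allylic alcohol
Product: 18 (S)-[3-(allyloxy)-4,5-bis(benzyloxy)phenyl][(R)-oxiran-2-yl]methanol (erythro)
Conditions: Ti(OiPr)4, L-(+)-DIPT, t-BuOOH (0.6 equiv), 4 Å MS, CH2Cl2, −20 °C
Reagents that add atoms: tert-butyl hydroperoxide, CC(C)(C)OO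
Why: Sharpless kinetic resolution: with L-(+)-DIPT the (R)-alcohol is epoxidised much faster and erythro-selectively, setting the oxirane carbon (R) while the carbinol carbon keeps its geometry (its letter becomes S only through a priority change), and the allyl aryl ether is not an allylic alcohol and stays untouched.

Step 12
Reactants: 18 erythro epoxy alcohol; 19 3,5-bis(benzyloxy)phenol
Product: 20 (R)-2-{(R)-[3-(allyloxy)-4,5-bis(benzyloxy)phenyl][3,5-bis(benzyloxy)phenoxy]methyl}oxirane
Conditions: PPh3, DIAD, toluene, 0 °C → rt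
Reagents that add atoms: none
Why: Mitsunobu etherification displaces the activated benzylic hydroxyl by the phenol in an SN2 step, inverting that carbon to R (the future C2') while the oxirane carbon is not involved.

Step 13
Reactants: 20 aryl ether epoxide
Product: 21 (2R,3R)-2-[3-(allyloxy)-4,5-bis(benzyloxy)phenyl]-5,7-bis(benzyloxy)chroman-3-ol
Conditions: (CF3)2CHOH/CH2Cl2, 0 °C → rt
Reagents that add atoms: none
Why: Intramolecular Friedel–Crafts epoxide–arene cyclisation (6-endo attack of the phloroglucinol-type ring on the terminal oxirane carbon, activated by the hydrogen-bond-donor solvent) forms C4'–C4a' without breaking a bond at C2' or C3', so the 2,3-cis flavan-3-ol results.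

Step 14
Reactants: 21 3'-O-allyl flavan-3-ol
Product: 22 (2R,3R)-5,7-bis(benzyloxy)-2-[3,4-bis(benzyloxy)-5-hydroxyphenyl]chroman-3-ol
Conditions: Pd(PPh3)4 (5 mol %), morpholine, THF, rt
Reagents that add atoms: none
Why: Zerovalent palladium ionises the allyl aryl ether to a π-allyl complex that morpholine intercepts (Tsuji–Trost deallylation), freeing the phenol while benzyl ethers are inert.

Step 15
Reactants: 22 diol; 23 3,4,5-tris(benzyloxy)benzoic acid (2.4 equiv)
Product: 24 (2R,3R)-5,7-bis(benzyloxy)-2-{3,4-bis(benzyloxy)-5-[3,4,5-tris(benzyloxy)benzoyloxy]phenyl}chroman-3-yl 3,4,5-tris(benzyloxy)benzoate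
Conditions: DCC, DMAP, CH2Cl2, rt
Reagents that add atoms: none
Why: Steglich esterification acylates both the phenol and the hindered secondary alcohol at oxygen, so C3' keeps its configuration.

Step 16
Reactants: 24 perbenzylated epigallocatechin digallate
Product: 25 8-bromo derivative of 24 (bromine on ring D next to the ring oxygen)
Conditions: NBS (1.05 equiv), CH2Cl2, −78 → −20 °C
Reagents that add atoms: N-bromosuccinimide, O=C1CCC(=O)N1Br
Why: Electrophilic aromatic bromination of 5,7-dialkoxyflavans with one equivalent of NBS goes to C8, the most reactive ring position, and the acylated ring E and gallate rings are too electron-poor to compete.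

Step 17
Reactants: 11 aldehyde; 25 C8'-brominated lower unit (1.5 equiv)
Product: 28 perbenzylated 8'-bromo dimer (25 bearing at C6' the 2,3-cis-3,4-trans 3,5,7-tris(benzyloxy)-2-[3,4-bis(benzyloxy)phenyl]chroman-4-yl group), via C4 silyl ether 26 (not isolated), via C4 cation 27 (not isolated)
Conditions: TMSOTf (2 equiv), 4 Å MS, CH2Cl2, −78 → −30 °C; then aq. NaHCO3
Reagents that add atoms: none
Why: TMSOTf turns the aldehyde of 11 into a silyloxycarbenium ion that the ortho carbon of the tris-oxygenated ring A attacks (intramolecular Friedel–Crafts hydroxyalkylation, 6-exo-trig closure of ring C, bond C4–C4a) to give silyl ether 26, and a second activation expels the siloxy group to give the benzylic cation 27, stabilised by the C5 and C7 oxygens, which C6' of 25 captures (intermolecular Friedel–Crafts arylation, bond C4–C6'). The closest known reactions are the acid-mediated condensation of one aldehyde with two electron-rich arenes and the Lewis-acid coupling of flavan C4 cations with C8-blocked flavan-3-ol nucleophiles. C4 is set by substrate control, since the half-chair cation is approached on the face anti to the C3 benzyloxy group and to the cis C2 aryl group, which gives the 3,4-trans (4β) product, while C2 and C3 are not touched. The step needs regiocontrol on both arenes: the two ortho carbons of ring A in 11 are equivalent, and in 25 the C8' bromine leaves C6' as the only activated position of ring D, the acylated ring E and the gallate rings being too electron-poor. If 25 adds to the aldehyde before ring A does, ionisation of that adduct and closure by ring A lead to the same product, so the order of the two arylations does not matter. Excess 25 and low temperature are chosen to keep the cation from being taken by ring A of product already formed.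

Step 18
Reactants: 28 perbenzylated 8'-bromo dimer
Product: 29 epicatechin-(4β→6)-epigallocatechin 3,3'-di-O-gallate (CNP0237700.1)
Conditions: H2 (1 atm), Pd(OH)2/C, Et3N (1.1 equiv), THF/H2O, rt
Reagents that add atoms: none
Why: Catalytic hydrogenolysis cleaves all fifteen benzyl ethers and hydrodehalogenates the aryl bromide in one operation, the amine taking up HBr so that the acid-labile interflavan bond and the esters survive, and no stereocentre is affected.

**Compound list**

1 | (S)-4-benzyl-2-oxazolidinone | O=C1N[C@@H](Cc2ccccc2)CO1 | starting material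
2 | benzyloxyacetyl chloride | O=C(Cl)COCc1ccccc1 | starting material
3 | lithium (S)-4-benzyl-2-oxooxazolidin-3-ide (not isolated) | [Li+].O=C1[N-][C@@H](Cc2ccccc2)CO1 | intermediate
4 | (S)-4-benzyl-3-[(benzyloxy)acetyl]oxazolidin-2-one | O=C(COCc1ccccc1)N1[C@@H](Cc2ccccc2)COC1=O | intermediate
5 | 3,4-bis(benzyloxy)benzaldehyde | O=Cc1ccc(OCc2ccccc2)c(OCc2ccccc2)c1 | starting material
6 | (Z)-dibutylboron enolate of 4 (not isolated) | CCCCB(CCCC)O/C(=C\OCc1ccccc1)N1[C@@H](Cc2ccccc2)COC1=O | intermediate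
7 | (S)-4-benzyl-3-[(2S,3R)-2-(benzyloxy)-3-[3,4-bis(benzyloxy)phenyl]-3-hydroxypropanoyl]oxazolidin-2-one | O=C([C@@H](OCc1ccccc1)[C@H](O)c1ccc(OCc2ccccc2)c(OCc2ccccc2)c1)N1[C@@H](Cc2ccccc2)COC1=O | intermediate
8 | (2S,3R)-2-(benzyloxy)-3-[3,4-bis(benzyloxy)phenyl]-3-hydroxy-N-methoxy-N-methylpropanamide | CON(C)C(=O)[C@@H](OCc1ccccc1)[C@H](O)c1ccc(OCc2ccccc2)c(OCc2ccccc2)c1 | intermediate
9 | 1,3-bis(benzyloxy)-5-bromobenzene | Brc1cc(OCc2ccccc2)cc(OCc2ccccc2)c1 | starting material
10 | (2S,3R)-2-(benzyloxy)-3-[3,4-bis(benzyloxy)phenyl]-3-[3,5-bis(benzyloxy)phenoxy]-N-methoxy-N-methylpropanamide | CON(C)C(=O)[C@@H](OCc1ccccc1)[C@H](Oc1cc(OCc2ccccc2)cc(OCc2ccccc2)c1)c1ccc(OCc2ccccc2)c(OCc2ccccc2)c1 | intermediate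
11 | (2S,3R)-2-(benzyloxy)-3-[3,4-bis(benzyloxy)phenyl]-3-[3,5-bis(benzyloxy)phenoxy]propanal | O=C[C@@H](OCc1ccccc1)[C@H](Oc1cc(OCc2ccccc2)cc(OCc2ccccc2)c1)c1ccc(OCc2ccccc2)c(OCc2ccccc2)c1 | intermediate
12 | methyl gallate | COC(=O)c1cc(O)c(O)c(O)c1 | starting material
13 | methyl 3,4-bis(benzyloxy)-5-hydroxybenzoate | COC(=O)c1cc(O)c(OCc2ccccc2)c(OCc2ccccc2)c1 | intermediate
14 | methyl 3-(allyloxy)-4,5-bis(benzyloxy)benzoate | COC(=O)c1cc(OCC=C)c(OCc2ccccc2)c(OCc2ccccc2)c1 | intermediate
15 | [3-(allyloxy)-4,5-bis(benzyloxy)phenyl]methanol | OCc1cc(OCC=C)c(OCc2ccccc2)c(OCc2ccccc2)c1 | intermediate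
16 | 3-(allyloxy)-4,5-bis(benzyloxy)benzaldehyde | O=Cc1cc(OCC=C)c(OCc2ccccc2)c(OCc2ccccc2)c1 | intermediate
17 | rac-1-[3-(allyloxy)-4,5-bis(benzyloxy)phenyl]prop-2-en-1-ol | C=CC(O)c1cc(OCC=C)c(OCc2ccccc2)c(OCc2ccccc2)c1 | intermediate
18 | (S)-[3-(allyloxy)-4,5-bis(benzyloxy)phenyl][(R)-oxiran-2-yl]methanol | O[C@@H](c1cc(OCC=C)c(OCc2ccccc2)c(OCc2ccccc2)c1)[C@H]1CO1 | intermediate
19 | 3,5-bis(benzyloxy)phenol | Oc1cc(OCc2ccccc2)cc(OCc2ccccc2)c1 | starting material
20 | (R)-2-{(R)-[3-(allyloxy)-4,5-bis(benzyloxy)phenyl][3,5-bis(benzyloxy)phenoxy]methyl}oxirane | C=CCOc1cc([C@@H](Oc2cc(OCc3ccccc3)cc(OCc3ccccc3)c2)[C@H]2CO2)cc(OCc2ccccc2)c1OCc1ccccc1 | intermediate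
21 | (2R,3R)-2-[3-(allyloxy)-4,5-bis(benzyloxy)phenyl]-5,7-bis(benzyloxy)chroman-3-ol | C=CCOc1cc([C@H]2Oc3cc(OCc4ccccc4)cc(OCc4ccccc4)c3C[C@H]2O)cc(OCc2ccccc2)c1OCc1ccccc1 | intermediate
22 | (2R,3R)-5,7-bis(benzyloxy)-2-[3,4-bis(benzyloxy)-5-hydroxyphenyl]chroman-3-ol | Oc1cc([C@H]2Oc3cc(OCc4ccccc4)cc(OCc4ccccc4)c3C[C@H]2O)cc(OCc2ccccc2)c1OCc1ccccc1 | intermediate
23 | 3,4,5-tris(benzyloxy)benzoic acid | OC(=O)c1cc(OCc2ccccc2)c(OCc2ccccc2)c(OCc2ccccc2)c1 | starting material
24 | (2R,3R)-5,7-bis(benzyloxy)-2-{3,4-bis(benzyloxy)-5-[3,4,5-tris(benzyloxy)benzoyloxy]phenyl}chroman-3-yl 3,4,5-tris(benzyloxy)benzoate | O=C(Oc1cc([C@H]2Oc3cc(OCc4ccccc4)cc(OCc4ccccc4)c3C[C@H]2OC(=O)c2cc(OCc3ccccc3)c(OCc3ccccc3)c(OCc3ccccc3)c2)cc(OCc2ccccc2)c1OCc1ccccc1)c1cc(OCc2ccccc2)c(OCc2ccccc2)c(OCc2ccccc2)c1 | intermediate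
25 | 8-bromo derivative of 24 (2R,3R; bromine at C8 of the chroman) | O=C(Oc1cc([C@H]2Oc3c(Br)c(OCc4ccccc4)cc(OCc4ccccc4)c3C[C@H]2OC(=O)c2cc(OCc3ccccc3)c(OCc3ccccc3)c(OCc3ccccc3)c2)cc(OCc2ccccc2)c1OCc1ccccc1)c1cc(OCc2ccccc2)c(OCc2ccccc2)c(OCc2ccccc2)c1 | intermediate
26 | 3,5,7-tris(benzyloxy)-2-[3,4-bis(benzyloxy)phenyl]-4-(trimethylsilyloxy)chroman, 2,3-cis with C2 and C3 as in 11, both C4 epimers (not isolated) | C[Si](C)(C)OC1c2c(OCc3ccccc3)cc(OCc3ccccc3)cc2O[C@H](c2ccc(OCc3ccccc3)c(OCc3ccccc3)c2)[C@@H]1OCc1ccccc1 | intermediate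
27 | 3,5,7-tris(benzyloxy)-2-[3,4-bis(benzyloxy)phenyl]chroman-4-ylium triflate, 2,3-cis (not isolated) | [CH+]1c2c(OCc3ccccc3)cc(OCc3ccccc3)cc2O[C@H](c2ccc(OCc3ccccc3)c(OCc3ccccc3)c2)[C@@H]1OCc1ccccc1.[O-]S(=O)(=O)C(F)(F)F | intermediate
28 | perbenzylated 8'-bromo dimer: 25 carrying at C6' the 3,5,7-tris(benzyloxy)-2-[3,4-bis(benzyloxy)phenyl]chroman-4-yl group, upper unit 2,3-cis and 3,4-trans (4β), C2 and C3 as in 11 | O=C(Oc1cc([C@H]2Oc3c(Br)c(OCc4ccccc4)c([C@H]4c5c(OCc6ccccc6)cc(OCc6ccccc6)cc5O[C@H](c5ccc(OCc6ccccc6)c(OCc6ccccc6)c5)[C@@H]4OCc4ccccc4)c(OCc4ccccc4)c3C[C@H]2OC(=O)c2cc(OCc3ccccc3)c(OCc3ccccc3)c(OCc3ccccc3)c2)cc(OCc2ccccc2)c1OCc1ccccc1)c1cc(OCc2ccccc2)c(OCc2ccccc2)c(OCc2ccccc2)c1 | intermediate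
29 | epicatechin-(4β→6)-epigallocatechin 3,3'-di-O-gallate (upper unit 2R,3R,4S; lower unit 2R,3R; gallates on the lower C3 oxygen and on one meta oxygen of ring E) | O=C(Oc1cc([C@H]2Oc3cc(O)c([C@H]4c5c(O)cc(O)cc5O[C@H](c5ccc(O)c(O)c5)[C@@H]4O)c(O)c3C[C@H]2OC(=O)c2cc(O)c(O)c(O)c2)cc(O)c1O)c1cc(O)c(O)c(O)c1 | target

**Step count and risk**

Total steps: 18. Longest linear sequence: 13 steps (steps 6–18, from methyl gallate 12 to the target 29); the aldehyde branch (steps 1–5) joins at step 17.

Steps most likely to fail: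

Step 17. The C4 cation may be consumed by self-condensation: C8 or C6 of ring A of dimer already formed can capture it faster than the hindered, bromine-deactivated C6' of 25, which would lead to oligomers. The fallback separates the two arylations and blocks the competing site. It sets out from 11: TMSOTf (catalytic) in CH2Cl2 with excess methanol and trimethyl orthoformate should close ring C and cap C4 as the methyl ether, giving the 4-methoxyflavan F1. NBS at −78 °C should then brominate C8 to give the 8-bromo-4-methoxyflavan F2. TMSOTf ionises F2 in the presence of one equivalent of 25 to give the 8,8'-dibromo dimer F3, and the conditions of step 18, with Et3N raised to cover two bromides, bring the route back at 29.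

Step 4. β-Hydride elimination from the palladium alkoxide of the hindered benzylic alcohol, giving the β-keto amide and the reduced arene, may outrun C–O reductive elimination. The fallback delivers the aryl group by oxidative copper coupling (Chan–Lam type) instead. It sets out from 9: Miyaura borylation [B2pin2, PdCl2(dppf), KOAc, dioxane] gives the pinacol boronate F4, and KHF2 in aqueous methanol gives the potassium aryltrifluoroborate F5. F5 should arylate the hydroxyl of 8 under Cu(OAc)2, DMAP, 4 Å MS and O2 in CH2Cl2 at room temperature, again at oxygen and therefore with retention, and the route is rejoined at 10.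

Step 11. Epoxidation of the poorly nucleophilic terminal alkene is slow, so the titanium Lewis acid has time to ionise or ring-open the electron-rich benzylic epoxy alcohol, and the resolution in any case discards half of the material. The fallback sets the absolute configuration by ketone reduction instead of resolution. It sets out from 17: MnO2 gives the aryl vinyl ketone F6, and CBS reduction with the (S)-oxazaborolidine and BH3·SMe2 gives the (R)-allylic alcohol F7. Hydroxyl-directed epoxidation of F7 with VO(acac)2 and t-BuOOH, which favours the erythro isomer, returns the route at 18.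

Further compounds
F1 | step 17 | 3,5,7-tris(benzyloxy)-2-[3,4-bis(benzyloxy)phenyl]-4-methoxychroman, 2,3-cis and 3,4-trans, C2 and C3 as in 11 | CO[C@H]1c2c(OCc3ccccc3)cc(OCc3ccccc3)cc2O[C@H](c2ccc(OCc3ccccc3)c(OCc3ccccc3)c2)[C@@H]1OCc1ccccc1
F2 | step 17 | 8-bromo derivative of F1 | CO[C@H]1c2c(OCc3ccccc3)cc(OCc3ccccc3)c(Br)c2O[C@H](c2ccc(OCc3ccccc3)c(OCc3ccccc3)c2)[C@@H]1OCc1ccccc1
F3 | step 17 | 8,8'-dibromo dimer (28 with a second bromine at C8 of the upper ring A) | O=C(Oc1cc([C@H]2Oc3c(Br)c(OCc4ccccc4)c([C@H]4c5c(OCc6ccccc6)cc(OCc6ccccc6)c(Br)c5O[C@H](c5ccc(OCc6ccccc6)c(OCc6ccccc6)c5)[C@@H]4OCc4ccccc4)c(OCc4ccccc4)c3C[C@H]2OC(=O)c2cc(OCc3ccccc3)c(OCc3ccccc3)c(OCc3ccccc3)c2)cc(OCc2ccccc2)c1OCc1ccccc1)c1cc(OCc2ccccc2)c(OCc2ccccc2)c(OCc2ccccc2)c1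
F4 | step 4 | 2-[3,5-bis(benzyloxy)phenyl]-4,4,5,5-tetramethyl-1,3,2-dioxaborolane | CC1(C)OB(OC1(C)C)c1cc(OCc2ccccc2)cc(OCc2ccccc2)c1
F5 | step 4 | potassium [3,5-bis(benzyloxy)phenyl]trifluoroborate | [K+].F[B-](F)(F)c1cc(OCc2ccccc2)cc(OCc2ccccc2)c1
F6 | step 11 | 1-[3-(allyloxy)-4,5-bis(benzyloxy)phenyl]prop-2-en-1-one | C=CC(=O)c1cc(OCC=C)c(OCc2ccccc2)c(OCc2ccccc2)c1
F7 | step 11 | (R)-1-[3-(allyloxy)-4,5-bis(benzyloxy)phenyl]prop-2-en-1-ol | C=C[C@@H](O)c1cc(OCC=C)c(OCc2ccccc2)c(OCc2ccccc2)c1
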